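A direct plan would assemble the ring carbons as an open chain by epoxide chemistry, bridge the two tertiary hydroxyls as a cyclic silylene, cleave two alkenes to the dialdehyde A1, close C1–C6 by an amine-catalysed aldol reaction to A2 and then grow the side chain stepwise through the dienal A3. Its weakest steps would be the silylene bridging of two hindered tertiary alcohols (forcing silylation, late fluoride release beside two acetates), the aldol ring closure (two new stereocentres resting on an untested conformational argument, with dehydration and epimerisation of the β-hydroxy aldehyde as exits) and the four-step linear growth of the triene (two Wittig homologations, aldol addition, elimination), which would add length without complexity.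

The cyclohexane is disconnected at C1–C2 and at the C3–O and C6–O bonds, exploiting the cis C1/C2 pair and a C3–C6 segment that maps onto a 1,3-diene. An acyclic (1E,3Z,5E)-triene, assembled from tiglaldehyde in two steps and carrying the C2, C3 and C5 methyls, closes by thermal disrotatory 6π-electrocyclisation to the cis cyclohexadiene, whose diene is trapped by singlet oxygen. One operation makes the ring and four stereocentres; the two allylic hydroxyls steer osmylation to the all-cis tetraol. No aldol closure occurs, the tertiary hydroxyls stay free, the chiral-pool dioxolane that biases the closure is the latent C1 formyl group, and the pyranone dienyl chain arrives in one cross-coupling.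

Key step: step 4

Remark: ring atoms keep one numbering in every intermediate, the triene included: C1 (side chain), C2 (methyl), C3 and C5 (tertiary carbinols), C4 and C6 (acetoxy carbons). Compounds 3 and 22 and Cl2CHB(pin) are taken as purchasable.

Step 1
Reactants: 1 tiglaldehyde, (E)-2-methylbut-2-enal
Product: 2 (2Z,4E)-2-iodo-4-methylhexa-2,4-diene
Conditions: EtPPh3+ I− (1.2 equiv), n-BuLi, THF, rt; I2, −78 °C; NaN(SiMe3)2, −20 °C; then 1, −78 → −20 °C; pentane work-up, kept cold and dark
Reagents that add atoms: ethyltriphenylphosphonium iodide, CC[P+](c1ccccc1)(c1ccccc1)c1ccccc1.[I-]; iodine, II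
Why: Stork–Zhao-type Wittig olefination with the α-iodo ylide should give the (Z)-2-iodoalkene, in which iodine (the future C5–C6 bond) is cis to C3, while the tiglyl C2=C3 geometry is carried over unchanged.

Step 2
Reactants: 3 (S)-2,2-dimethyl-1,3-dioxolane-4-carbaldehyde
Product: 4 2-{(E)-2-[(4R)-2,2-dimethyl-1,3-dioxolan-4-yl]ethenyl}-4,4,5,5-tetramethyl-1,3,2-dioxaborolane
Conditions: CrCl2 (8 equiv), LiI (4 equiv), Cl2CHB(pin) (2 equiv), THF, rt
Reagents that add atoms: 2-(dichloromethyl)-4,4,5,5-tetramethyl-1,3,2-dioxaborolane, ClC(Cl)B1OC(C)(C)C(C)(C)O1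
Why: Takai–Utimoto boron olefination (addition of the gem-dichromium reagent to the aldehyde, then elimination) should give the (E)-alkenylboronate without touching the α-stereocentre, whose descriptor changes from S to R only because the substituent priorities change.

Step 3
Reactants: 2 (2Z,4E)-2-iodo-4-methylhexa-2,4-diene; 4 alkenylboronate
Product: 5 (4R)-4-[(1E,3Z,5E)-3,5-dimethylhepta-1,3,5-trien-1-yl]-2,2-dimethyl-1,3-dioxolane
Conditions: Pd(dppf)Cl2 (5 mol%), aq. K3PO4 (3 equiv), THF, 25 °C, dark; crude triene used at once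
Reagents that add atoms: alkenylboronate (4), CC1(C)OC[C@H](O1)/C=C/B1OC(C)(C)C(C)(C)O1
Why: Suzuki–Miyaura coupling of an alkenyl iodide with an alkenylboronate proceeds with retention at both partners and at room temperature, so the (1E,3Z,5E)-triene (E at C1=C6, Z at C5=C4, E at C3=C2) should be obtained before it cyclises.

Step 4
Reactants: 5 (1E,3Z,5E)-triene
Product: 7 endoperoxide (2,3-dioxabicyclo[2.2.2]oct-5-ene; O–O across C3 and C6 on the face opposite to the C1 dioxolanyl and C2 methyl groups), via cis-cyclohexadiene 6 (not isolated)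
Conditions: degassed toluene (0.02 M), BHT (cat.), 90 °C, dark; then 0 °C, O2, tetraphenylporphyrin (0.5 mol%), white LED; chromatography
Reagents that add atoms: oxygen, O=O
Why: On heating, the s-cis,s-cis conformer of the (1E,3Z,5E)-triene undergoes the thermally allowed disrotatory 6π-electrocyclisation (the classical hexatriene to cyclohexa-1,3-diene closure) that forms the C1–C2 bond, and the ring-locked s-cis diene so formed is trapped in the same flask by singlet oxygen in a suprafacial [4+2] cycloaddition (the ascaridole-type photooxygenation of cyclohexa-1,3-dienes) that forms the C3–O and C6–O bonds. The carbocycle closes in the 6π disrotatory mode between the two triene termini, and the 2,3-dioxabicyclo[2.2.2]octene closes in the [4+2] mode across C3 and C6. C1 and C2 come out cis because the outer substituents of the two E termini turn to the same face in the disrotatory motion; which of the two cis rings forms is biased by the dioxolane stereocentre, bond formation at C1 being expected anti to the allylic C–O bond with the allylic hydrogen near the triene plane, and the minor cis isomer, being a diastereomer, is removed by chromatography of 7. C3 and C6 are controlled by the cis pair at C1 and C2, one member of which is always pseudoaxial, so that singlet oxygen adds to the opposite face of the diene. The step needs the triene geometry to survive until closure, which the moderate temperature secures against E/Z isomerisation and [1,5]-hydrogen shifts, and it needs cycloaddition to win over the ene reaction of singlet oxygen, which the s-cis geometry of the cyclic diene secures.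

Step 5
Reactants: 7 endoperoxide
Product: 8 cis-ene-1,4-diol (C4=C5 alkene; tertiary C3–OH and secondary C6–OH on the face opposite to the C1 and C2 substituents)
Conditions: Zn dust (10 equiv), AcOH (5 equiv), CH2Cl2, 0 °C → rt
Reagents that add atoms: none
Why: Reductive cleavage of the peroxide O–O bond by zinc in acetic acid leaves both C–O bonds untouched, so the C3 and C6 hydroxyls keep the configuration set in step 4.

Step 6
Reactants: 8 cis-ene-1,4-diol
Product: 10 all-cis tetraol (C3, C4, C5 and C6 hydroxyls on one face; C1 dioxolanyl and the C2, C3 and C5 methyls on the other), via osmate ester 9 (not isolated)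
Conditions: OsO4 (1.05 equiv), TMEDA (1.1 equiv), CH2Cl2, −78 °C; then aq. Na2SO3, THF, 60 °C
Reagents that add atoms: osmium tetroxide, O=[Os](=O)(=O)=O
Why: Hydrogen-bond-directed syn-dihydroxylation with the OsO4·TMEDA complex: both allylic hydroxyls (C3 and C6) lie on the same face and should deliver the reagent to that face of the C4=C5 bond, which sets C4 and C5 cis to the existing oxygens after hydrolysis of the osmate ester.

Step 7
Reactants: 10 all-cis tetraol
Product: 11 C4,C6-diacetate (C3 and C5 hydroxyls free)
Conditions: Ac2O (3 equiv), pyridine, DMAP (0.1 equiv), CH2Cl2, 0 °C → rt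
Reagents that add atoms: acetic anhydride, CC(=O)OC(C)=O
Why: DMAP-catalysed acylation should esterify the two secondary hydroxyls (C4 and C6) and leave the two hindered tertiary ones free, which is the acylation pattern of the target, so no protecting group is needed on the ring.

Step 8
Reactants: 11 C4,C6-diacetate
Product: 13 ring aldehyde (C1 formyl; C4,C6-diacetate; C3,C5-diol), via terminal diol 12 (not isolated)
Conditions: H5IO6 (2 equiv), EtOAc, rt
Reagents that add atoms: none
Why: Periodic acid should hydrolyse the terminal isopropylidene acetal and cleave the liberated 1,2-diol in one pot (glycol cleavage) to the C1 aldehyde, the ring holding no free vicinal diol once C4 and C6 are acetylated and the base-free medium sparing the β-acetoxy aldehyde.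

Step 9
Reactants: 13 ring aldehyde
Product: 14 1,1-dibromoalkene (C1 bears CH=CBr2)
Conditions: CBr4 (2 equiv), PPh3 (2 equiv), Zn dust (2 equiv), CH2Cl2, rt, 24 h; then 13, 0 °C → rt
Reagents that add atoms: carbon tetrabromide, BrC(Br)(Br)Br
Why: Dibromomethylenation with the preformed, non-basic ylide Ph3P=CBr2 (first stage of the Corey–Fuchs sequence, zinc variant) should convert the aldehyde into the 1,1-dibromoalkene without β-elimination of the C6 acetate or epimerisation at C1.

Step 10
Reactants: 15 methyl 2-methyl-3-oxopentanoate; 16 N-methoxy-N-methylpropanamide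
Product: 18 methyl 2,4-dimethyl-3,5-dioxoheptanoate (mixture of stereoisomers and enol forms), via keto ester dianion 17 (not isolated)
Conditions: NaH (1.1 equiv), THF, 0 °C; n-BuLi (1.05 equiv), 0 °C; then 16, −78 → 0 °C; aq. HCl
Reagents that add atoms: N-methoxy-N-methylpropanamide (16), CCC(=O)N(C)OC
Why: Claisen-type C-acylation of the β-keto ester 1,3-dianion at its γ-carbon by the N-methoxy-N-methylamide should give the triketide, the chelated tetrahedral intermediate preventing over-addition.

Step 11
Reactants: 18 methyl 2,4-dimethyl-3,5-dioxoheptanoate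
Product: 19 6-ethyl-4-hydroxy-3,5-dimethyl-2H-pyran-2-one
Conditions: DBU (1.5 equiv), toluene, reflux
Reagents that add atoms: none
Why: Base-mediated enol lactonisation (acyl substitution of the methyl ester by the C5 enolate oxygen) should close the 2-pyranone with loss of methanol.

Step 12
Reactants: 19 6-ethyl-4-hydroxy-3,5-dimethyl-2H-pyran-2-one
Product: 21 6-ethyl-2-methoxy-3,5-dimethyl-4H-pyran-4-one, via hydroxypyrylium triflate 20 (not isolated)
Conditions: MeOTf (1.2 equiv), CH2Cl2, rt; aq. NaHCO3
Reagents that add atoms: methyl trifluoromethanesulfonate, COS(=O)(=O)C(F)(F)F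
Why: O-methylation by the hard alkylating agent should occur at the lactone carbonyl oxygen, and proton loss from the hydroxypyrylium ion then gives the 2-methoxy-4-pyranone and not the 4-methoxy-2-pyranone.

Step 13
Reactants: 22 (E)-3-(tributylstannyl)prop-2-en-1-ol
Product: 23 (E)-3-(tributylstannyl)prop-2-enal
Conditions: MnO2 (15 equiv), CH2Cl2, rt
Reagents that add atoms: none
Why: Allylic oxidation with activated manganese dioxide should give the enal with the E geometry and the carbon–tin bond intact.

Step 14
Reactants: 21 6-ethyl-2-methoxy-3,5-dimethyl-4H-pyran-4-one; 23 (E)-3-(tributylstannyl)prop-2-enal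
Product: 25 6-[(E)-3-hydroxy-5-(tributylstannyl)pent-4-en-2-yl]-2-methoxy-3,5-dimethyl-4H-pyran-4-one (diastereomer mixture), via lithiated pyranone 24 (not isolated)
Conditions: 21 (1.2 equiv), LiN(SiMe3)2 (1.15 equiv), THF, −78 °C; then 23, −78 °C; aq. NH4Cl at −78 °C
Reagents that add atoms: (E)-3-(tributylstannyl)prop-2-enal (23), O=C/C=C/[Sn](CCCC)(CCCC)CCCC
Why: Aldol addition of the pyranone-stabilised (vinylogous enolate) carbanion of the 6-ethyl group should occur 1,2 at the enal, and both new stereocentres disappear in the next step.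

Step 15
Reactants: 25 aldol adduct
Product: 27 2-methoxy-3,5-dimethyl-6-[(2E,4E)-5-(tributylstannyl)penta-2,4-dien-2-yl]-4H-pyran-4-one, via allylic mesylate 26 (not isolated)
Conditions: MsCl (1.5 equiv), Et3N (3 equiv), CH2Cl2, 0 °C; then DBU (3 equiv), 0 °C → rt; chromatography on Et3N-deactivated silica
Reagents that add atoms: none
Why: Mesylation followed by E1cB elimination through the pyranone-stabilised carbanion should give the conjugated dienylstannane, the new trisubstituted alkene forming as the thermodynamically preferred E isomer in which the chain avoids the pyranone C5 methyl.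

Step 16
Reactants: 14 1,1-dibromoalkene; 27 dienylstannane
Product: 28 (Z)-bromotriene, 6-[(2E,4E,6Z)-6-bromo-7-(ring C1)hepta-2,4,6-trien-2-yl]-2-methoxy-3,5-dimethyl-4H-pyran-4-one (amaurone B with bromine in place of the methyl group on the alkene carbon next to the ring CH=)
Conditions: 27 (1.2 equiv), Pd2(dba)3 (2.5 mol%), tri(2-furyl)phosphine (15 mol%), toluene, 80 °C
Reagents that add atoms: dienylstannane (27), COc1oc(/C(C)=C/C=C/[Sn](CCCC)(CCCC)CCCC)c(C)c(=O)c1C
Why: Stille coupling of a 1,1-dibromoalkene is known to take place selectively at the less hindered bromine trans to the substituent (here the ring) with tri(2-furyl)phosphine in toluene, which should place the dienyl chain trans to the ring with retention of the stannane geometry, while the neutral conditions spare the acetates and the free tertiary hydroxyls.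

Step 17
Reactants: 28 (Z)-bromotriene
Product: 29 amaurone B
Conditions: Me2Zn (4 equiv), Pd(PtBu3)2 (5 mol%), THF, 0 °C → rt; aq. NH4Cl
Reagents that add atoms: dimethylzinc, C[Zn]C
Why: Negishi methylation of the remaining hindered alkenyl bromide is the known second stage of the dibromoalkene route to trisubstituted alkenes and should replace bromine by methyl with retention (methyl cis to the ring, E alkene), dimethylzinc being unreactive toward the acetates and the pyranone.

Compound list
1 | tiglaldehyde, (E)-2-methylbut-2-enal | C/C=C(C)/C=O | starting material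
2 | (2Z,4E)-2-iodo-4-methylhexa-2,4-diene | C/C=C(C)/C=C(/C)I | intermediate
3 | (S)-2,2-dimethyl-1,3-dioxolane-4-carbaldehyde | O=C[C@@H]1COC(C)(C)O1 | starting material
4 | 2-{(E)-2-[(4R)-2,2-dimethyl-1,3-dioxolan-4-yl]ethenyl}-4,4,5,5-tetramethyl-1,3,2-dioxaborolane | CC1(C)OC[C@H](O1)/C=C/B1OC(C)(C)C(C)(C)O1 | intermediate
5 | (4R)-4-[(1E,3Z,5E)-3,5-dimethylhepta-1,3,5-trien-1-yl]-2,2-dimethyl-1,3-dioxolane | CC1(C)OC[C@H](O1)/C=C/C(C)=C\C(C)=C\C | intermediate
6 | (4R)-2,2-dimethyl-4-[(1S,6S)-3,5,6-trimethylcyclohexa-2,4-dien-1-yl]-1,3-dioxolane (cis at ring C1 and C2) | CC1(C)OC[C@H](O1)[C@@H]2[C@H](C)C(C)=CC(C)=C2 | intermediate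
7 | endoperoxide: (4R)-dioxolanyl trimethyl-2,3-dioxabicyclo[2.2.2]oct-5-ene, O–O across C3 and C6 opposite to the C1 and C2 substituents | CC1(C)OC[C@H](O1)[C@@H]2[C@H](C)[C@@](C)(O3)C=C(C)[C@H]2O3 | intermediate
8 | cis-ene-1,4-diol (C3–OH and C6–OH opposite to the C1 and C2 substituents; C4=C5 alkene) | CC1(C)OC[C@H](O1)[C@@H]2[C@H](C)[C@@](C)(O)C=C(C)[C@H]2O | intermediate
9 | TMEDA-ligated osmate ester (hexavalent osmium) of the C4,C5-diol | CC1(C)OC[C@H](O1)[C@@H]2[C@H](C)[C@@](C)(O)[C@@H](O3)[C@@](C)(O[Os]3(=O)=O)[C@H]2O.CN(C)CCN(C)C | intermediate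
10 | all-cis tetraol (C3, C4, C5, C6 hydroxyls on one face) | CC1(C)OC[C@H](O1)[C@@H]2[C@H](C)[C@@](C)(O)[C@@H](O)[C@@](C)(O)[C@H]2O | intermediate
11 | C4,C6-diacetate of 10 | CC1(C)OC[C@H](O1)[C@@H]2[C@H](C)[C@@](C)(O)[C@@H](OC(C)=O)[C@@](C)(O)[C@H]2OC(C)=O | intermediate
12 | terminal (R)-1,2-diol from acetal hydrolysis of 11 | OC[C@H](O)[C@@H]1[C@H](C)[C@@](C)(O)[C@@H](OC(C)=O)[C@@](C)(O)[C@H]1OC(C)=O | intermediate
13 | ring aldehyde (C1 formyl, C4,C6-diacetate, C3,C5-diol; ring configuration of the target) | O=C[C@@H]1[C@H](C)[C@@](C)(O)[C@@H](OC(C)=O)[C@@](C)(O)[C@H]1OC(C)=O | intermediate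
14 | 1,1-dibromoalkene (C1 bears CH=CBr2) | BrC(Br)=C[C@@H]1[C@H](C)[C@@](C)(O)[C@@H](OC(C)=O)[C@@](C)(O)[C@H]1OC(C)=O | intermediate
15 | methyl 2-methyl-3-oxopentanoate | CCC(=O)C(C)C(=O)OC | starting material
16 | N-methoxy-N-methylpropanamide | CCC(=O)N(C)OC | starting material
17 | sodium lithium 1,3-dianion of 15 | [Na+].[Li+].C[CH-]C(=O)[C-](C)C(=O)OC | intermediate
18 | methyl 2,4-dimethyl-3,5-dioxoheptanoate | CCC(=O)C(C)C(=O)C(C)C(=O)OC | intermediate
19 | 6-ethyl-4-hydroxy-3,5-dimethyl-2H-pyran-2-one | CCc1oc(=O)c(C)c(O)c1C | intermediate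
20 | 6-ethyl-4-hydroxy-2-methoxy-3,5-dimethylpyrylium trifluoromethanesulfonate | CCc1[o+]c(OC)c(C)c(O)c1C.[O-]S(=O)(=O)C(F)(F)F | intermediate
21 | 6-ethyl-2-methoxy-3,5-dimethyl-4H-pyran-4-one | CCc1oc(OC)c(C)c(=O)c1C | intermediate
22 | (E)-3-(tributylstannyl)prop-2-en-1-ol | OC/C=C/[Sn](CCCC)(CCCC)CCCC | starting material
23 | (E)-3-(tributylstannyl)prop-2-enal | O=C/C=C/[Sn](CCCC)(CCCC)CCCC | intermediate
24 | lithium salt of 21 deprotonated at the ethyl CH2 | [Li+].C[CH-]c1oc(OC)c(C)c(=O)c1C | intermediate
25 | 6-[(E)-3-hydroxy-5-(tributylstannyl)pent-4-en-2-yl]-2-methoxy-3,5-dimethyl-4H-pyran-4-one (diastereomer mixture) | COc1oc(C(C)C(O)/C=C/[Sn](CCCC)(CCCC)CCCC)c(C)c(=O)c1C | intermediate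
26 | methanesulfonate of 25 | COc1oc(C(C)C(OS(C)(=O)=O)/C=C/[Sn](CCCC)(CCCC)CCCC)c(C)c(=O)c1C | intermediate
27 | 2-methoxy-3,5-dimethyl-6-[(2E,4E)-5-(tributylstannyl)penta-2,4-dien-2-yl]-4H-pyran-4-one | COc1oc(/C(C)=C/C=C/[Sn](CCCC)(CCCC)CCCC)c(C)c(=O)c1C | intermediate
28 | (Z)-bromotriene (amaurone B with Br in place of the alkene methyl next to the ring) | COc1oc(/C(C)=C/C=C/C(Br)=C/[C@@H]2[C@H](C)[C@@](C)(O)[C@@H](OC(C)=O)[C@@](C)(O)[C@H]2OC(C)=O)c(C)c(=O)c1C | intermediate
29 | amaurone B | COc1oc(/C(C)=C/C=C/C(C)=C/[C@@H]2[C@H](C)[C@@](C)(O)[C@@H](OC(C)=O)[C@@](C)(O)[C@H]2OC(C)=O)c(C)c(=O)c1C | target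

Total step count: 17. Longest linear sequence: 10 steps (steps 1, 3, 4, 5, 6, 7, 8, 9, 16, 17, from tiglaldehyde).

Steps most likely to fail

Step 4. The risk is a weak or reversed facial bias of the dioxolane stereocentre during ring closure, which would leave the wanted cis isomer as the minor one; thermal [1,5]-hydrogen shift and ene oxygenation would be lesser drains. The fallback would change the stereocontrolling element to its mirror image, so that the wanted ring configuration becomes the favoured diastereomer. It would set out from 2. Suzuki coupling with the (S,E)-alkenylboronate F2, made by the same boron olefination from (R)-2,2-dimethyl-1,3-dioxolane-4-carbaldehyde F1, would give the (4S)-triene F3. Heating would give the (4S)-dioxolanyl cis-cyclohexadiene F4 and photooxygenation the endoperoxide F5. Zinc reduction would give the ene-diol F6, directed osmylation through the osmate ester F7 the tetraol F8, and acetylation the diacetate F9. Periodic acid, through the terminal diol F10, would then give aldehyde 13, where the fallback comes back to the route because the dioxolane carbon is excised there.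

Step 6. The risk is slow osmylation of the hindered trisubstituted alkene, or attack from the face of the C1 and C2 substituents if hydrogen-bond delivery fails. The fallback would invert the order of the two oxygenation events, so that the bicyclic skeleton and not hydrogen bonding controls the face. It would set out from 7. Catalytic OsO4 with N-methylmorpholine N-oxide would dihydroxylate the C4=C5 bond from the peroxide side, the other face being blocked by the dioxolanyl and methyl groups on the C1–C2 bridge, to give the peroxy diol F11. Zinc in acetic acid would then cleave the O–O bond and come back to the route at tetraol 10.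

Step 17. The risk is partial loss of alkene geometry at the hindered bromodiene during the palladium cycle, or acetyl migration started by zinc alkoxides of the tertiary hydroxyls. The fallback would bring in the methyl group together with the alkene by carbonyl olefination in place of cross-coupling. It would set out from 13. Wittig reaction with 2-(triphenylphosphoranylidene)propanal would give the (E)-enal F12, and a second Wittig reaction with (triphenylphosphoranylidene)acetaldehyde the (2E,4E)-dienal F13. Aldol addition of the lithiated pyranone 24 would give the dienylic alcohol F14, and mesylation to the mesylate F15 followed by DBU elimination would come back to the route at the target 29.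

Further compounds
F1 | step 4 | (R)-2,2-dimethyl-1,3-dioxolane-4-carbaldehyde | O=C[C@H]1COC(C)(C)O1
F2 | step 4 | 2-{(E)-2-[(4S)-2,2-dimethyl-1,3-dioxolan-4-yl]ethenyl}-4,4,5,5-tetramethyl-1,3,2-dioxaborolane | CC1(C)OC[C@@H](O1)/C=C/B1OC(C)(C)C(C)(C)O1
F3 | step 4 | (4S)-4-[(1E,3Z,5E)-3,5-dimethylhepta-1,3,5-trien-1-yl]-2,2-dimethyl-1,3-dioxolane | CC1(C)OC[C@@H](O1)/C=C/C(C)=C\C(C)=C\C
F4 | step 4 | (4S)-dioxolanyl cis-cyclohexadiene with the ring configuration of 6 | CC1(C)OC[C@@H](O1)[C@@H]2[C@H](C)C(C)=CC(C)=C2
F5 | step 4 | (4S)-dioxolanyl endoperoxide with the ring configuration of 7 | CC1(C)OC[C@@H](O1)[C@@H]2[C@H](C)[C@@](C)(O3)C=C(C)[C@H]2O3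
F6 | step 4 | (4S)-dioxolanyl cis-ene-1,4-diol | CC1(C)OC[C@@H](O1)[C@@H]2[C@H](C)[C@@](C)(O)C=C(C)[C@H]2O
F7 | step 4 | TMEDA-ligated osmate ester (hexavalent osmium) of the (4S)-dioxolanyl series | CC1(C)OC[C@@H](O1)[C@@H]2[C@H](C)[C@@](C)(O)[C@@H](O3)[C@@](C)(O[Os]3(=O)=O)[C@H]2O.CN(C)CCN(C)C
F8 | step 4 | (4S)-dioxolanyl all-cis tetraol | CC1(C)OC[C@@H](O1)[C@@H]2[C@H](C)[C@@](C)(O)[C@@H](O)[C@@](C)(O)[C@H]2O
F9 | step 4 | (4S)-dioxolanyl C4,C6-diacetate | CC1(C)OC[C@@H](O1)[C@@H]2[C@H](C)[C@@](C)(O)[C@@H](OC(C)=O)[C@@](C)(O)[C@H]2OC(C)=O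
F10 | step 4 | terminal (S)-1,2-diol of the C4,C6-diacetate | OC[C@@H](O)[C@@H]1[C@H](C)[C@@](C)(O)[C@@H](OC(C)=O)[C@@](C)(O)[C@H]1OC(C)=O
F11 | step 6 | peroxy diol (C4,C5-diol of endoperoxide 7, hydroxyls on the peroxide face) | CC1(C)OC[C@H](O1)[C@@H]2[C@H](C)[C@@](C)(O3)[C@@H](O)[C@@](C)(O)[C@H]2O3
F12 | step 17 | (E)-2-methyl-3-(ring C1)propenal, C4,C6-diacetate | O=C/C(C)=C/[C@@H]1[C@H](C)[C@@](C)(O)[C@@H](OC(C)=O)[C@@](C)(O)[C@H]1OC(C)=O
F13 | step 17 | (2E,4E)-4-methyl-5-(ring C1)penta-2,4-dienal, C4,C6-diacetate | O=C/C=C/C(C)=C/[C@@H]1[C@H](C)[C@@](C)(O)[C@@H](OC(C)=O)[C@@](C)(O)[C@H]1OC(C)=O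
F14 | step 17 | aldol adduct of 24 and F13 (dienylic alcohol, diastereomer mixture) | COc1oc(C(C)C(O)/C=C/C(C)=C/[C@@H]2[C@H](C)[C@@](C)(O)[C@@H](OC(C)=O)[C@@](C)(O)[C@H]2OC(C)=O)c(C)c(=O)c1C
F15 | step 17 | methanesulfonate of F14 | COc1oc(C(C)C(OS(C)(=O)=O)/C=C/C(C)=C/[C@@H]2[C@H](C)[C@@](C)(O)[C@@H](OC(C)=O)[C@@](C)(O)[C@H]2OC(C)=O)c(C)c(=O)c1C
A1 | direct plan | silylene-bridged C4-acetoxy heptanedial | O=CC[C@H](C)[C@@](C)(O[Si]1(C(C)C)C(C)C)[C@@H](OC(C)=O)[C@@](C)(O1)C=O
A2 | direct plan | silylene-bridged cyclohexane β-hydroxy aldehyde | O=C[C@@H]2[C@H](C)[C@@](C)(O[Si]1(C(C)C)C(C)C)[C@@H](OC(C)=O)[C@@](C)(O1)[C@H]2O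
A3 | direct plan | silylene-bridged (2E,4E)-dienal, C4,C6-diacetate | O=C/C=C/C(C)=C/[C@@H]2[C@H](C)[C@@](C)(O[Si]1(C(C)C)C(C)C)[C@@H](OC(C)=O)[C@@](C)(O1)[C@H]2OC(C)=O
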